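**Retrosynthetic overview**
1. Ring B is opened at C9–C27 (intramolecular vinylogous aldol of a lactone A dienolate onto the C27 methyl ketone); lactone A is detached at C9–C10 (Negishi coupling of a C10 alkylzinc with enol triflate 40).
2. Ring E is opened at C16–C17 (aldol condensation of the lactone F enolate with a C16 aldehyde, then hydrogenation).
3. The strategy rests on quaternary C22, which is bonded to C17 inside γ-lactone F (C17, C18, O20, C21, C22): C17–C22 is cut to a C21 diazoacetate on a bicyclo[3.2.1]octanone (rings C and D) that carries a tertiary C22–H bond (rhodium carbene 1,5 C–H insertion).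
4. Ring C is opened at C23–C25 (bridging α-alkylation of an extended dienolate, which leaves a C22=C21 methylene for face-selective hydroboration); C16 comes from an orthoformate.
5. C12 comes from an Ireland–Claisen rearrangement with chirality transfer and ring D from 2-methylcyclohexane-1,3-dione; rings form in the order D, C, F, E, A, B.

Key step: step 19

Remark: atom labels C1 to O31 follow the order of the atoms in the target SMILES; C26 is epimerisable next to the C27 carbonyl, so the C26 epimers formed in step 5 are carried together and converge in step 13 (C14 is likewise left unassigned until step 16).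

**Route**

Step 1
Reactants: 1 2-methylcyclohexane-1,3-dione
Product: 2 2-methyl-3-oxocyclohex-1-en-1-yl trifluoromethanesulfonate
Conditions: Tf2O, pyridine, CH2Cl2, −78 to 0 °C
Reagents that add atoms: trifluoromethanesulfonic anhydride, O=S(=O)(OS(=O)(=O)C(F)(F)F)C(F)(F)F
Why: O-sulfonylation of the enol of a symmetrical cyclic 1,3-diketone (enol triflate formation) should give the vinylogous acyl triflate as a cross-coupling electrophile.

Step 2
Reactants: 2 2-methyl-3-oxocyclohex-1-en-1-yl trifluoromethanesulfonate; 3 potassium [2-(benzyloxy)ethyl]trifluoroborate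
Product: 4 3-[2-(benzyloxy)ethyl]-2-methylcyclohex-2-en-1-one
Conditions: PdCl2(dppf) (dppf = 1,1'-bis(diphenylphosphino)ferrocene, 5 mol %), Cs2CO3, THF/H2O, 70 °C
Reagents that add atoms: none
Why: B-alkyl Suzuki–Miyaura coupling of a primary alkyltrifluoroborate with an electron-poor alkenyl triflate should place the C11–C10–OBn chain on the carbon that becomes C12.

Step 3
Reactants: 4 3-[2-(benzyloxy)ethyl]-2-methylcyclohex-2-en-1-one
Product: 5 (S)-3-[2-(benzyloxy)ethyl]-2-methylcyclohex-2-en-1-ol
Conditions: (R)-1-methyl-3,3-diphenyltetrahydro-1H,3H-pyrrolo[1,2-c][1,3,2]oxazaborole (10 mol %), BH3·SMe2, THF, −20 °C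
Reagents that add atoms: none
Why: Corey–Bakshi–Shibata 1,2-reduction of an α-substituted enone, in which the catalyst tells the C(CH3)= arm from the CH2 arm, should give the (S)-carbinol at the future C23, the centre that steers C12 in step 5.

Step 4
Reactants: 5 (S)-3-[2-(benzyloxy)ethyl]-2-methylcyclohex-2-en-1-ol; 6 but-3-enoic acid
Product: 7 (S)-3-[2-(benzyloxy)ethyl]-2-methylcyclohex-2-en-1-yl but-3-enoate
Conditions: N,N'-dicyclohexylcarbodiimide, 4-(dimethylamino)pyridine (5 mol %), CH2Cl2, 0 °C
Reagents that add atoms: none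
Why: Steglich esterification at 0 °C should acylate the secondary allylic alcohol without moving the β,γ double bond of the acid into conjugation.

Step 5
Reactants: 7 (S)-3-[2-(benzyloxy)ethyl]-2-methylcyclohex-2-en-1-yl but-3-enoate
Product: 10 2-{1-[2-(benzyloxy)ethyl]-2-methylcyclohex-2-en-1-yl}but-3-enoic acid (C12 as in the target; both C26 epimers), via silyl ketene acetal 8 (not isolated), via trimethylsilyl ester 9 (not isolated)
Conditions: LiN(iPr)2, Me3SiCl, THF, −78 to 60 °C; then 1 M HCl
Reagents that add atoms: none
Why: Ireland–Claisen rearrangement of the O-silyl dienolate is suprafacial, so the new C12–C26 bond forms on the ring face that carried the C–O bond and the (S)-carbinol fixes quaternary C12, whereas C26 is not controlled here and is corrected in step 13.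

Step 6
Reactants: 10 2-{1-[2-(benzyloxy)ethyl]-2-methylcyclohex-2-en-1-yl}but-3-enoic acid
Product: 11 2-{1-[2-(benzyloxy)ethyl]-2-methylcyclohex-2-en-1-yl}but-3-en-1-ol (C25 alcohol)
Conditions: LiAlH4, THF, 0 °C to rt
Reagents that add atoms: none
Why: Hydride reduction of the carboxylic acid to the primary alcohol should leave the two alkenes and the benzyl ether untouched and removes the acidity of C26–H.

Step 7
Reactants: 11 C25 alcohol
Product: 12 tert-butyldimethylsilyl ether of 11
Conditions: tert-butyldimethylsilyl chloride, imidazole, DMF, rt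
Reagents that add atoms: tert-butyldimethylsilyl chloride, CC(C)(C)[Si](C)(C)Cl
Why: Silylation of the primary alcohol keeps C25 inert during the oxidation and the two enolate methylations that follow.

Step 8
Reactants: 12 silyl ether
Product: 13 4-[2-(benzyloxy)ethyl]-4-[1-(tert-butyldimethylsilyloxy)but-3-en-2-yl]-3-methylcyclohex-2-en-1-one (C30 ketone)
Conditions: CrO3, 3,5-dimethylpyrazole, CH2Cl2, −20 °C
Reagents that add atoms: chromium trioxide, O=[Cr](=O)=O
Why: Chromium trioxide–dimethylpyrazole allylic oxidation of a trisubstituted cyclohexene should attack its only allylic ring methylene (C30) and give the conjugated enone.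

Step 9
Reactants: 13 enone
Product: 14 6-methyl derivative of 13 (methyl C15 on C14; both C14 epimers)
Conditions: LiN(iPr)2, THF, −78 °C; MeI, −78 to −40 °C
Reagents that add atoms: iodomethane, CI
Why: Kinetic deprotonation of the enone at the α' methylene C14 and methylation of the cross-conjugated enolate (enolate alkylation) should install C15 and make later alkylation at C14 less likely.

Step 10
Reactants: 14 6-methyl enone
Product: 15 4-[2-(benzyloxy)ethyl]-4-[1-(tert-butyldimethylsilyloxy)but-3-en-2-yl]-2,3,6-trimethylcyclohex-2-en-1-one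
Conditions: KOtBu (1.05 equiv), t-BuOH/THF, 0 °C; MeI
Reagents that add atoms: iodomethane, CI
Why: Under equilibrating conditions the extended dienolate (γ-deprotonation at C21) is alkylated at its α-carbon C23 (dienolate α-alkylation) and the product returns to conjugation, which installs C24 with limiting base to hold back a second methylation.

Step 11
Reactants: 15 2,3,6-trimethyl enone
Product: 16 4-[2-(benzyloxy)ethyl]-4-(1-bromobut-3-en-2-yl)-2,3,6-trimethylcyclohex-2-en-1-one
Conditions: Ph3PBr2, CH2Cl2, rt
Reagents that add atoms: triphenylphosphine dibromide, BrP(Br)(c1ccccc1)(c1ccccc1)c1ccccc1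
Why: Triphenylphosphine dibromide converts a primary silyl ether directly into the bromide (deoxybromination), which arms C25 only after both methyl groups are in place.

Step 12
Reactants: 16 bromide
Product: 17 5-[2-(benzyloxy)ethyl]-1,3-dimethyl-8-methylidene-6-vinylbicyclo[3.2.1]octan-2-one (rings C and D; both C26 and C14 epimers)
Conditions: KOtBu, t-BuOH/THF, rt to 50 °C
Reagents that add atoms: none
Why: Intramolecular α-alkylation of the extended dienolate is a 5-(enolexo)-exo-tet closure that forms C23–C25, ring C and quaternary C23 (its configuration is imposed by the tether from C12) and leaves the C22=C21 methylene, while attack through C21 would need an enolendo closure.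

Step 13
Reactants: 17 vinyl bicyclooctanone
Product: 19 6-exo-acetyl-5-[2-(benzyloxy)ethyl]-1,3-dimethyl-8-methylidenebicyclo[3.2.1]octan-2-one (C26 as in the target), via C26-epimeric methyl ketone 18 (not isolated)
Conditions: PdCl2 (10 mol %), CuCl, O2 (1 atm), DMF/H2O, rt; then NaOMe (0.2 equiv), MeOH, rt
Reagents that add atoms: water, O
Why: Tsuji–Wacker oxidation converts only the monosubstituted alkene into the methyl ketone, and base equilibration at C26 should then favour the exo acetyl group because an endo acetyl group would press against the axial hydrogen on C14 under ring D.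

Step 14
Reactants: 19 exo methyl ketone
Product: 20 5-[2-(benzyloxy)ethyl]-1,3-dimethyl-8-methylidene-6-exo-(2-methyl-1,3-dioxolan-2-yl)bicyclo[3.2.1]octan-2-one
Conditions: 1,2-bis(trimethylsilyloxy)ethane, Me3SiOTf (5 mol %), CH2Cl2, −78 to −20 °C
Reagents that add atoms: 1,2-bis(trimethylsilyloxy)ethane, C[Si](C)(C)OCCO[Si](C)(C)C
Why: Silyl-triflate-catalysed ketalisation with the bis-silyl glycol should protect the methyl ketone only, because the C30 ketone lies between a quaternary and a tertiary carbon.

Step 15
Reactants: 20 dioxolane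
Product: 22 5-[2-(benzyloxy)ethyl]-8-(hydroxymethyl)-1,3-dimethyl-6-exo-(2-methyl-1,3-dioxolan-2-yl)bicyclo[3.2.1]octan-2-one (C21 syn to the C25–C26 bridge), via B-alkyl-9-borabicyclononane 21 (not isolated)
Conditions: 9-borabicyclo[3.3.1]nonane, THF, rt to 50 °C; then NaOH, H2O2, 0 °C
Reagents that add atoms: hydrogen peroxide, OO
Why: Hydroboration–oxidation puts boron on C21 and hydrogen on C22 from the face over the three-carbon bridge, because the exo dioxolanyl group on C26 screens the face over the C25–C26 bridge, so C21 ends syn to that bridge and C22–H points where C17 must later enter.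

Step 16
Reactants: 22 C21 alcohol
Product: 24 5-[2-(benzyloxy)ethyl]-3-(dimethoxymethyl)-8-(hydroxymethyl)-1,3-dimethyl-6-exo-(2-methyl-1,3-dioxolan-2-yl)bicyclo[3.2.1]octan-2-one (C16 exo on C14), via bis(trimethylsilyl) derivative 23 (not isolated)
Conditions: Me3SiOTf, Et3N, CH2Cl2, 0 °C to rt; crude 23, HC(OMe)3, Me3SiOTf (10 mol %), CH2Cl2, −78 °C; then K2CO3, MeOH
Reagents that add atoms: trimethyl orthoformate, COC(OC)OC
Why: Mukaiyama-type addition of the only possible silyl enol ether (C30=C14) to the dimethoxycarbenium ion should occur on the exo face away from the C25–C26 bridge, which sets quaternary C14 with C16 on the side of C22 and C15 endo, while the alcohol is masked in the flask as its silyl ether.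

Step 17
Reactants: 24 acetal alcohol; 25 bromoacetyl bromide
Product: 26 bromoacetate of 24 at O20
Conditions: NaHCO3, MeCN, 0 °C
Reagents that add atoms: none
Why: Acylation of the primary C21 alcohol with an acid bromide under buffered conditions should leave the acetal and the ketal intact.

Step 18
Reactants: 26 bromoacetate
Product: 27 diazoacetate of 24 at O20 (precursor of the key step)
Conditions: N,N'-ditosylhydrazine, DBU, THF, 0 °C
Reagents that add atoms: N,N'-ditosylhydrazine, Cc1ccc(cc1)S(=O)(=O)NNS(=O)(=O)c1ccc(C)cc1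
Why: Displacement of bromide by the ditosylhydrazine anion and twofold sulfinate elimination (diazoacetate synthesis from bromoacetates) gives the diazo ester without a strong base or an acid.

Step 19
Reactants: 27 diazoacetate
Product: 28 spiro γ-lactone on the bicyclo[3.2.1]octanone (lactone F; C17–C22 formed)
Conditions: Rh2(NHCOCH3)4 (1 mol %), CH2Cl2, reflux, slow addition of 27 at high dilution
Reagents that add atoms: none
Why: The rhodium carbene formed from 27 with loss of N2 inserts into the axial tertiary C22–H bond through a three-centre transition state with hydride-transfer character, so that the C17–C22 bond grows where the C–H bond was. The closest known reaction is the γ-lactone-forming 1,5 C–H insertion of alkyl diazoacetates under dirhodium carboxamidate catalysis. Lactone F (C17, C18, O20, C21, C22) closes as a five-membered ring by 1,5-insertion, and the ester tether offers no other C–H bond at that distance apart from the C21–H bonds of a four-membered alternative. C22 becomes quaternary with retention, so C17 lies over the three-carbon bridge because C21 was placed syn to the C25–C26 bridge in step 15, and no other stereocentre is formed. The step needs site selectivity for C22–H over the C21–H bonds, the ketal and acetal oxygens and the benzyl ring; the electron-rich tertiary C–H bond, the five-membered transition ring and the less electrophilic acetamidate-ligated carbene, added slowly to suppress dimerisation, should secure it.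

Step 20
Reactants: 28 spiro lactone
Product: 29 keto aldehyde (C16 formyl on C14; C27 methyl ketone; lactone F; benzyl ether)
Conditions: 2 M HCl, THF, 40 °C
Reagents that add atoms: water, O
Why: Acid hydrolysis removes the dimethyl acetal and the dioxolane together, and the non-enolisable β-keto aldehyde is stable to acid (acetal hydrolysis).

Step 21
Reactants: 29 keto aldehyde
Product: 30 tetracyclic β-hydroxy lactone (ring E closed; C16 carbinol; C16 and C17 epimers)
Conditions: LiN(SiMe3)2 (2.5 equiv), THF, −78 to −30 °C; then NH4Cl (aq)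
Reagents that add atoms: none
Why: In this intramolecular aldol addition the excess amide turns the methyl ketone into an enolate that cannot reach C16 and the lactone into its C17 enolate, which closes ring E on the neighbouring aldehyde in a 6-(enolexo)-exo-trig mode, the new centres at C16 and C17 being removed or reset in steps 22 and 23.

Step 22
Reactants: 30 β-hydroxy lactone
Product: 32 α,β-unsaturated lactone with a C16=C17 bond in the bicyclo[2.2.2]octene, via mesylate 31 (not isolated)
Conditions: MsCl, Et3N, CH2Cl2, 0 °C; then DBU, rt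
Reagents that add atoms: none
Why: Mesylation and base-induced E1cB elimination through the lactone enolate give the conjugated alkene whichever C16/C17 diastereomer is present, and DBU keeps C26 in its favoured exo configuration.

Step 23
Reactants: 32 unsaturated lactone
Product: 33 saturated pentacyclic keto lactone with free C10 alcohol (C17 as in the target)
Conditions: H2 (3 atm), Pd on carbon, EtOAc/EtOH, rt
Reagents that add atoms: none
Why: Heterogeneous hydrogenation should add H2 to the strained alkene from the face flanked by the flat C30 carbonyl and not from the face flanked by the C13 methylene and the C11 chain, which puts the C17 hydrogen on the side of C30, and the same catalyst hydrogenolyses the benzyl ether.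

Step 24
Reactants: 33 C10 alcohol
Product: 34 C10 iodide
Conditions: I2, PPh3, imidazole, CH2Cl2, 0 °C to rt
Reagents that add atoms: iodine, II
Why: Appel-type iodination converts the unhindered primary alcohol under neutral conditions that the ketones and the lactone tolerate.

Step 25
Reactants: 35 methyl furan-2-carboxylate
Product: 36 2-(furan-2-yl)propan-2-ol
Conditions: MeMgBr (2.2 equiv), THF, 0 °C; then NH4Cl (aq)
Reagents that add atoms: methylmagnesium bromide, C[Mg]Br
Why: Double Grignard addition to the ester gives the tertiary furyl carbinol that carries C2 and its two methyl groups.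

Step 26
Reactants: 36 2-(furan-2-yl)propan-2-ol
Product: 37 6-hydroxy-2,2-dimethyl-2H-pyran-3(6H)-one
Conditions: N-bromosuccinimide, NaHCO3, NaOAc, THF/H2O, 0 °C
Reagents that add atoms: water, O
Why: Achmatowicz oxidative ring expansion of a furyl carbinol gives the pyranone lactol with the gem-dimethyl carbon next to the ketone.

Step 27
Reactants: 37 pyranone lactol
Product: 38 6,6-dimethyl-2H-pyran-2,5(6H)-dione
Conditions: CrO3, H2SO4, acetone/H2O, 0 °C
Reagents that add atoms: none
Why: Chromic acid oxidation of the lactol gives the lactone carbonyl C5 (lactol to lactone oxidation).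

Step 28
Reactants: 38 ene-dione lactone
Product: 39 6,6-dimethyldihydro-2H-pyran-2,5(6H)-dione
Conditions: H2 (1 atm), Pd on carbon, EtOAc, rt
Reagents that add atoms: none
Why: Catalytic hydrogenation saturates the electron-poor alkene of the ene-dione and leaves both carbonyl groups.

Step 29
Reactants: 39 keto lactone
Product: 40 6,6-dimethyl-2-oxo-3,6-dihydro-2H-pyran-5-yl trifluoromethanesulfonate
Conditions: KN(SiMe3)2 (1.05 equiv), N-phenylbis(trifluoromethanesulfonimide), THF, −78 °C
Reagents that add atoms: N-phenylbis(trifluoromethanesulfonimide), O=S(=O)(N(c1ccccc1)S(=O)(=O)C(F)(F)F)C(F)(F)F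
Why: The ketone can enolise only toward its one α-methylene and is more acidic than the lactone, so O-triflation of that enolate (enol triflate formation) gives the C8=C9 enol triflate with the leaving group on C9.

Step 30
Reactants: 34 C10 iodide; 40 enol triflate
Product: 42 pentacyclic keto lactone bearing 6,6-dimethyl-2-oxo-3,6-dihydro-2H-pyran-5-yl on C10, via alkylzinc iodide 41 (not isolated)
Conditions: Zn dust, LiCl, THF, 40 °C; then 40, PdCl2(dppf) (5 mol %), THF, 50 °C
Reagents that add atoms: none
Why: Zinc insertion into the primary iodide tolerates ketones and lactones, and Negishi coupling of the alkylzinc with the enol triflate forms C9–C10 and delivers lactone A as its β,γ-unsaturated isomer.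

Step 31
Reactants: 42 β,γ-unsaturated lactone methyl ketone
Product: 43 CNP0222978.4 (target)
Conditions: LiN(SiMe3)2 (1.1 equiv), THF, −78 to −40 °C; then NH4Cl (aq)
Reagents that add atoms: none
Why: In this intramolecular vinylogous aldol addition the C7 protons of the β,γ-unsaturated lactone are the most acidic in 42, the lithium dienolate can reach the C27 ketone only through its γ-carbon C9 (six-membered ring B against an eight-membered alternative), and a chair-like lithium-bridged transition state with the ketone methyl equatorial and the carbonyl oxygen axial on the side of C21 over the C7=C8 arm should set C9 and C27 as in the target.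

**Compound list**
1 | 2-methylcyclohexane-1,3-dione | CC1C(=O)CCCC1=O | starting material
2 | 2-methyl-3-oxocyclohex-1-en-1-yl trifluoromethanesulfonate | CC1=C(OS(=O)(=O)C(F)(F)F)CCCC1=O | intermediate
3 | potassium [2-(benzyloxy)ethyl]trifluoroborate | [K+].F[B-](F)(F)CCOCc1ccccc1 | starting material
4 | 3-[2-(benzyloxy)ethyl]-2-methylcyclohex-2-en-1-one | CC1=C(CCOCc2ccccc2)CCCC1=O | intermediate
5 | (S)-3-[2-(benzyloxy)ethyl]-2-methylcyclohex-2-en-1-ol | O[C@H]1CCCC(CCOCc2ccccc2)=C1C | intermediate
6 | but-3-enoic acid | C=CCC(=O)O | starting material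
7 | (S)-3-[2-(benzyloxy)ethyl]-2-methylcyclohex-2-en-1-yl but-3-enoate | C=CCC(=O)O[C@H]1CCCC(CCOCc2ccccc2)=C1C | intermediate
8 | O-trimethylsilyl ketene acetal of 7 (dienol form) | C=CC=C(O[Si](C)(C)C)O[C@H]1CCCC(CCOCc2ccccc2)=C1C | intermediate (not isolated)
9 | trimethylsilyl ester of 10 | C[Si](C)(C)OC(=O)C(C=C)[C@]1(CCOCc2ccccc2)CCCC=C1C | intermediate (not isolated)
10 | 2-{1-[2-(benzyloxy)ethyl]-2-methylcyclohex-2-en-1-yl}but-3-enoic acid, C12 as in the target, both C26 epimers | OC(=O)C(C=C)[C@]1(CCOCc2ccccc2)CCCC=C1C | intermediate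
11 | 2-{1-[2-(benzyloxy)ethyl]-2-methylcyclohex-2-en-1-yl}but-3-en-1-ol, both C26 epimers | OCC(C=C)[C@]1(CCOCc2ccccc2)CCCC=C1C | intermediate
12 | tert-butyldimethylsilyl ether of 11 | CC(C)(C)[Si](C)(C)OCC(C=C)[C@]1(CCOCc2ccccc2)CCCC=C1C | intermediate
13 | 4-[2-(benzyloxy)ethyl]-4-[1-(tert-butyldimethylsilyloxy)but-3-en-2-yl]-3-methylcyclohex-2-en-1-one | CC(C)(C)[Si](C)(C)OCC(C=C)[C@]1(CCOCc2ccccc2)CCC(=O)C=C1C | intermediate
14 | 6-methyl derivative of 13, both C14 epimers | CC(C)(C)[Si](C)(C)OCC(C=C)[C@]1(CCOCc2ccccc2)CC(C)C(=O)C=C1C | intermediate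
15 | 4-[2-(benzyloxy)ethyl]-4-[1-(tert-butyldimethylsilyloxy)but-3-en-2-yl]-2,3,6-trimethylcyclohex-2-en-1-one | CC(C)(C)[Si](C)(C)OCC(C=C)[C@]1(CCOCc2ccccc2)CC(C)C(=O)C(C)=C1C | intermediate
16 | 4-[2-(benzyloxy)ethyl]-4-(1-bromobut-3-en-2-yl)-2,3,6-trimethylcyclohex-2-en-1-one | BrCC(C=C)[C@]1(CCOCc2ccccc2)CC(C)C(=O)C(C)=C1C | intermediate
17 | 5-[2-(benzyloxy)ethyl]-1,3-dimethyl-8-methylidene-6-vinylbicyclo[3.2.1]octan-2-one, both C26 and C14 epimers | c1ccccc1COCC[C@@]12CC(C)C(=O)[C@](C)(CC2C=C)C1=C | intermediate
18 | 6-acetyl analogue of 17 as C26 epimer mixture | c1ccccc1COCC[C@@]12CC(C)C(=O)[C@](C)(CC2C(C)=O)C1=C | intermediate (not isolated)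
19 | 6-exo-acetyl-5-[2-(benzyloxy)ethyl]-1,3-dimethyl-8-methylidenebicyclo[3.2.1]octan-2-one | c1ccccc1COCC[C@@]12CC(C)C(=O)[C@](C)(C[C@H]2C(C)=O)C1=C | intermediate
20 | 6-exo-(2-methyl-1,3-dioxolan-2-yl) analogue of 19 | c1ccccc1COCC[C@@]12CC(C)C(=O)[C@](C)(C[C@H]2C3(C)OCCO3)C1=C | intermediate
21 | B-alkyl-9-borabicyclo[3.3.1]nonane from 20 (boron on C21) | c1ccccc1COCC[C@@]12CC(C)C(=O)[C@](C)(C[C@H]2C3(C)OCCO3)[C@@H]1CB4C5CCCC4CCC5 | intermediate (not isolated)
22 | 8-(hydroxymethyl) ketal, C21 syn to the C25–C26 bridge | c1ccccc1COCC[C@@]12CC(C)C(=O)[C@](C)(C[C@H]2C3(C)OCCO3)[C@@H]1CO | intermediate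
23 | trimethylsilyl enol ether (C30=C14) and C21 trimethylsilyl ether of 22 | c1ccccc1COCC[C@@]12CC(C)=C(O[Si](C)(C)C)[C@](C)(C[C@H]2C3(C)OCCO3)[C@@H]1CO[Si](C)(C)C | intermediate (not isolated)
24 | C14 dimethoxymethyl (C16) C21 alcohol | c1ccccc1COCC[C@@]12C[C@@](C)(C(OC)OC)C(=O)[C@](C)(C[C@H]2C3(C)OCCO3)[C@@H]1CO | intermediate
25 | bromoacetyl bromide | BrCC(Br)=O | starting material
26 | bromoacetate of 24 | c1ccccc1COCC[C@@]12C[C@@](C)(C(OC)OC)C(=O)[C@](C)(C[C@H]2C3(C)OCCO3)[C@@H]1COC(=O)CBr | intermediate
27 | diazoacetate of 24 (key-step precursor) | c1ccccc1COCC[C@@]12C[C@@](C)(C(OC)OC)C(=O)[C@](C)(C[C@H]2C3(C)OCCO3)[C@@H]1COC(=O)C=[N+]=[N-] | intermediate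
28 | spiro γ-lactone (lactone F) on the bicyclo[3.2.1]octanone (key-step product) | c1ccccc1COCC[C@@]12C[C@@](C)(C(OC)OC)C(=O)[C@](C)(C[C@H]2C4(C)OCCO4)[C@]13COC(=O)C3 | intermediate
29 | C16 aldehyde, C27 methyl ketone spiro lactone | c1ccccc1COCC[C@@]12C[C@@](C)(C=O)C(=O)[C@](C)(C[C@H]2C(C)=O)[C@]13COC(=O)C3 | intermediate
30 | ring E β-hydroxy lactone, C16 and C17 epimers | c1ccccc1COCC[C@@]12C[C@@]3(C)C(O)C4C(=O)OC[C@]41[C@@](C)(C[C@H]2C(C)=O)C3=O | intermediate
31 | C16 mesylate of 30 | c1ccccc1COCC[C@@]12C[C@@]3(C)C(OS(C)(=O)=O)C4C(=O)OC[C@]41[C@@](C)(C[C@H]2C(C)=O)C3=O | intermediate (not isolated)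
32 | C16=C17 unsaturated lactone | c1ccccc1COCC[C@@]12C[C@@]3(C)C=C4C(=O)OC[C@]41[C@@](C)(C[C@H]2C(C)=O)C3=O | intermediate
33 | saturated keto lactone with C10 alcohol | OCC[C@@]12C[C@@]3(C)C[C@H]4C(=O)OC[C@]41[C@@](C)(C[C@H]2C(C)=O)C3=O | intermediate
34 | C10 iodide | ICC[C@@]12C[C@@]3(C)C[C@H]4C(=O)OC[C@]41[C@@](C)(C[C@H]2C(C)=O)C3=O | intermediate
35 | methyl furan-2-carboxylate | COC(=O)c1ccco1 | starting material
36 | 2-(furan-2-yl)propan-2-ol | CC(C)(O)c1ccco1 | intermediate
37 | 6-hydroxy-2,2-dimethyl-2H-pyran-3(6H)-one | CC1(C)OC(O)C=CC1=O | intermediate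
38 | 6,6-dimethyl-2H-pyran-2,5(6H)-dione | CC1(C)OC(=O)C=CC1=O | intermediate
39 | 6,6-dimethyldihydro-2H-pyran-2,5(6H)-dione | CC1(C)OC(=O)CCC1=O | intermediate
40 | 6,6-dimethyl-2-oxo-3,6-dihydro-2H-pyran-5-yl trifluoromethanesulfonate | CC1(C)OC(=O)CC=C1OS(=O)(=O)C(F)(F)F | intermediate
41 | C10 alkylzinc iodide from 34 | I[Zn]CC[C@@]12C[C@@]3(C)C[C@H]4C(=O)OC[C@]41[C@@](C)(C[C@H]2C(C)=O)C3=O | intermediate (not isolated)
42 | keto lactone with β,γ-unsaturated lactone A on C10 | O=C1CC=C(CC[C@@]23C[C@@]4(C)C[C@H]5C(=O)OC[C@]52[C@@](C)(C[C@H]3C(C)=O)C4=O)C(C)(C)O1 | intermediate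
43 | CNP0222978.4 | CC1(C)OC(=O)C=C[C@]12CC[C@@]13C[C@@]4(C)C[C@H]5C(=O)OC[C@]51[C@@](C)(C[C@H]3[C@@]2(C)O)C4=O | target

**Step count**
Total: 31 steps. Longest linear sequence: 26 steps (steps 1–24, 30 and 31); the enol triflate branch is steps 25–29.

**Steps most likely to fail**

Step 19. The carbene may dimerise, attack the ketal or acetal oxygens, or insert into a C21–H bond, because the tertiary C22–H bond sits between two quaternary carbons and is hard to reach. The fallback sets out from 24 and returns at 29. Dess–Martin oxidation of 24 gives the C21 aldehyde F1. Its potassium enolate (KH, THF), which is exocyclic at C22, is alkylated with tert-butyl bromoacetate from the face over the three-carbon bridge to give the C22-quaternary aldehyde ester F2. NaBH4 reduces only the aldehyde and gives the hydroxy ester F3. CF3CO2H/H2O then removes the tert-butyl group, closes lactone F and unmasks C16 and C27, which gives 29.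

Step 15. The borane may add to the wrong face of the C22=C21 bond (poor facial selectivity), which would leave C21 anti to the C25–C26 bridge. The fallback sets out from 19 and returns at 22; it uses a ring that only the wanted C22 epimer can form. NaBH4 reduces the methyl ketone of 19 to the C27 alcohol F4. Hydroboration–oxidation without regard to the face gives the diol F5 as a C22 mixture. 2,2,6,6-Tetramethylpiperidin-1-oxyl with PhI(OAc)2 oxidises the primary alcohol to the aldehyde, and DBU equilibrates C22 through the enol until all material is held as the six-membered lactol F6 between C21 and the exo C27 oxygen. NaBH4 opens F6 to the syn diol F7. NaOCl in acetic acid oxidises only the secondary alcohol to the hydroxy ketone F8, and ketalisation as in step 14 gives 22.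

Step 31. Enolisation may take place at the methyl ketone and not at lactone A, the aldolate may revert, or the closure may give the wrong face at C9 or C27. The fallback sets out from 42 and returns at 43; it makes the dienolate by reduction and not by deprotonation. mCPBA epoxidises the C8=C9 bond of 42 to the β,γ-epoxy lactone F9. Et3N opens F9 by β-elimination to the γ-hydroxy α,β-unsaturated lactone F10. Trifluoroacetic anhydride and pyridine give the trifluoroacetate F11. SmI2 (THF, −78 °C) then expels the γ-acyloxy group and forms a samarium dienolate, which adds through C9 to the C27 ketone in a metal-bridged transition state and gives 43.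

**Further compounds**
F1 | step 19 | C21 aldehyde from 24 | c1ccccc1COCC[C@@]12C[C@@](C)(C(OC)OC)C(=O)[C@](C)(C[C@H]2C3(C)OCCO3)[C@@H]1C=O
F2 | step 19 | C22-quaternary aldehyde with tert-butyl acetate arm (C17, C18) | c1ccccc1COCC[C@@]12C[C@@](C)(C(OC)OC)C(=O)[C@](C)(C[C@H]2C3(C)OCCO3)[C@@]1(C=O)CC(=O)OC(C)(C)C
F3 | step 19 | C21 hydroxy tert-butyl ester | c1ccccc1COCC[C@@]12C[C@@](C)(C(OC)OC)C(=O)[C@](C)(C[C@H]2C3(C)OCCO3)[C@@]1(CO)CC(=O)OC(C)(C)C
F4 | step 15 | C27 alcohol of 19, C27 epimers | c1ccccc1COCC[C@@]12CC(C)C(=O)[C@](C)(C[C@H]2C(C)O)C1=C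
F5 | step 15 | C21, C27 diol as C22 mixture | c1ccccc1COCC[C@@]12CC(C)C(=O)[C@](C)(C[C@H]2C(C)O)C1CO
F6 | step 15 | six-membered lactol between C21 and O on C27 | c1ccccc1COCC[C@@]12CC(C)C(=O)[C@](C)(C[C@H]2C(C)O3)[C@@H]1C3O
F7 | step 15 | C21, C27 diol with C21 syn to the C25–C26 bridge | c1ccccc1COCC[C@@]12CC(C)C(=O)[C@](C)(C[C@H]2C(C)O)[C@@H]1CO
F8 | step 15 | C21 alcohol with exo acetyl on C26 | c1ccccc1COCC[C@@]12CC(C)C(=O)[C@](C)(C[C@H]2C(C)=O)[C@@H]1CO
F9 | step 31 | C8–C9 epoxide of 42 | O=C1CC2OC2(CC[C@@]34C[C@@]5(C)C[C@H]6C(=O)OC[C@]63[C@@](C)(C[C@H]4C(C)=O)C5=O)C(C)(C)O1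
F10 | step 31 | C9 hydroxy α,β-unsaturated lactone | O=C1C=CC(O)(CC[C@@]23C[C@@]4(C)C[C@H]5C(=O)OC[C@]52[C@@](C)(C[C@H]3C(C)=O)C4=O)C(C)(C)O1
F11 | step 31 | C9 trifluoroacetate of F10 | O=C1C=CC(OC(=O)C(F)(F)F)(CC[C@@]23C[C@@]4(C)C[C@H]5C(=O)OC[C@]52[C@@](C)(C[C@H]3C(C)=O)C4=O)C(C)(C)O1
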